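The cyclohexane ring of the fused lactone (hexahydro-2-benzofuran-1(3H)-one numbering) is cut at C3a–C4 and C6–C7 into two three-carbon pieces. The key step exploits that C7a bears the lactone carbonyl, so C7–C7a–C3a is a 2-substituted acrylate (a Morita–Baylis–Hillman unit), and that C4 bears an acyl group, so C4–C5–C6 can come from a 2-methyl-1,3-dicarbonyl compound with a temporary C5 ketone. A cinchona-catalysed allylic alkylation joins C4 to C3a and a Michael addition then closes C6–C7: a [3+3] annulation that forms both bonds and sets C3a and C4. Its precursors are Morita–Baylis–Hillman carbonate 4 and β-keto amide 6.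

Key step: step 4

Remark: the sense of induction in the two catalyst-controlled steps (4 and 11) is assigned by analogy with simpler substrates; the pseudo-enantiomeric catalyst, (DHQ)2PHAL or (S)-BINOL, would be used if the opposite sense is found.

Step 1
Reactants: 1 tert-butyl acrylate; 2 2,2-dimethoxyacetaldehyde
Product: 3 tert-butyl 3-hydroxy-4,4-dimethoxy-2-methylidenebutanoate (racemic)
Conditions: DABCO (1 equiv), 1,4-dioxane/H2O, rt
Reagents that add atoms: none
Why: Morita–Baylis–Hillman reaction of an acrylate with an activated α-alkoxy aldehyde; the carbinol centre is racemic and is erased in step 4.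

Step 2
Reactants: 3 tert-butyl 3-hydroxy-4,4-dimethoxy-2-methylidenebutanoate
Product: 4 tert-butyl 3-[(tert-butoxycarbonyl)oxy]-4,4-dimethoxy-2-methylidenebutanoate (racemic)
Conditions: Boc2O, DMAP (cat.), CH2Cl2, 0 °C to rt
Reagents that add atoms: di-tert-butyl dicarbonate, CC(C)(C)OC(=O)OC(=O)OC(C)(C)C
Why: DMAP-catalysed O-acylation of the secondary allylic alcohol gives the carbonate, whose leaving group releases the tert-butoxide base needed in step 4.

Step 3
Reactants: 5 1-(morpholin-4-yl)butane-1,3-dione
Product: 6 2-methyl-1-(morpholin-4-yl)butane-1,3-dione (racemic, configurationally labile)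
Conditions: MeI (1.0 equiv), K2CO3, acetone, rt
Reagents that add atoms: iodomethane, CI
Why: C-alkylation of the 1,3-dicarbonyl enolate installs the future C4 methyl group; the stereocentre is mobile and is fixed only in step 4.

Step 4
Reactants: 4 tert-butyl 3-[(tert-butoxycarbonyl)oxy]-4,4-dimethoxy-2-methylidenebutanoate; 6 2-methyl-1-(morpholin-4-yl)butane-1,3-dione
Product: 8 tert-butyl (1R,2S,3R)-2-(dimethoxymethyl)-3-methyl-3-(morpholine-4-carbonyl)-4-oxocyclohexane-1-carboxylate, via open-chain allylation product 7 (not isolated)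
Conditions: (DHQD)2PHAL (10 mol%), toluene, 30 °C; then t-BuOK (20 mol%), 18-crown-6 (20 mol%), THF, −20 to 0 °C
Reagents that add atoms: none
Why: The quinuclidine nitrogen of (DHQD)2PHAL displaces the carbonate of 4 in an SN2′ step to give a chiral allylammonium ion and tert-butoxide, which deprotonates 6; the enolate attacks the carbinol-derived carbon (C3a) in a second SN2′ step, forming C3a–C4 and regenerating the 2-substituted acrylate in 7, and catalytic t-BuOK then enolises the acetyl group so that its methyl carbon (C6) adds to the acrylate CH2 (C7). The sequence is an asymmetric allylic alkylation of a Morita–Baylis–Hillman carbonate followed by an intramolecular Michael addition, i.e. a formal [3+3] (Lawton-type α,α′) annulation of a 1,3-dicarbonyl compound. The ring closes in a 6-endo-trig mode with respect to the acrylate (both enolate carbons also end up in the ring), through a chair in which the dimethoxymethyl group is axial to avoid allylic strain with the ester. C3a is set by the catalyst (face of the allylammonium ion), and C4 is set in the same bond formation by a staggered approach with the methyl group anti to the acrylate carbon and the bulky morpholine amide beside H-3a instead of beside the acetal; C7a–H is epimerisable (drawn trans) and is erased in step 7. The step needs attack at C3a and not at the CH2 terminus, which the ammonium (SN2′/SN2′) pathway secures, and C–C closure at C7 in place of acylation, which the tert-butyl ester and the absence of any other enolisable ketone position secure.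

Step 5
Reactants: 8 tert-butyl (1R,2S,3R)-2-(dimethoxymethyl)-3-methyl-3-(morpholine-4-carbonyl)-4-oxocyclohexane-1-carboxylate
Product: 9 tert-butyl (1R,5R,6S)-6-(dimethoxymethyl)-5-methyl-5-(morpholine-4-carbonyl)-4-[(trifluoromethanesulfonyl)oxy]cyclohex-3-ene-1-carboxylate
Conditions: KN(SiMe3)2 (1.1 equiv), THF, −78 °C; then PhNTf2, −78 to 0 °C
Reagents that add atoms: N-phenylbis(trifluoromethanesulfonimide), O=S(=O)(N(c1ccccc1)S(=O)(=O)C(F)(F)F)C(F)(F)F
Why: Kinetic deprotonation takes the ketone α-CH2 (more acidic than the ester α-CH, and the only ketone α-position since the other is quaternary) and O-sulfonylation gives a single enol triflate.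

Step 6
Reactants: 9 tert-butyl (1R,5R,6S)-6-(dimethoxymethyl)-5-methyl-5-(morpholine-4-carbonyl)-4-[(trifluoromethanesulfonyl)oxy]cyclohex-3-ene-1-carboxylate
Product: 10 tert-butyl (1R,2S,3S)-2-(dimethoxymethyl)-3-methyl-3-(morpholine-4-carbonyl)cyclohexane-1-carboxylate
Conditions: H2 (1 atm), PtO2, NaHCO3, EtOAc, rt
Reagents that add atoms: none
Why: Hydrogenolysis of the enol triflate with saturation over PtO2 (deoxygenation of a ketone by way of its enol triflate) removes the temporary C5 oxygen without creating a stereocentre, while NaHCO3 traps the triflic acid so that acetal and tert-butyl ester survive.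

Step 7
Reactants: 10 tert-butyl (1R,2S,3S)-2-(dimethoxymethyl)-3-methyl-3-(morpholine-4-carbonyl)cyclohexane-1-carboxylate
Product: 11 tert-butyl (1S,2R,3S)-2-(dimethoxymethyl)-1,3-dimethyl-3-(morpholine-4-carbonyl)cyclohexane-1-carboxylate
Conditions: LiN(i-Pr)2 (1.3 equiv), THF, −78 °C; then MeI, DMPU, −78 to −30 °C
Reagents that add atoms: iodomethane, CI
Why: Alkylation of the lithium ester enolate (the only acidic C–H) should occur anti to the vicinal dimethoxymethyl group and anti to the axial ring methyl, the known preference of 2-substituted cyclohexanecarboxylate and podocarpate-type enolates, so the ester ends cis to the acetal as the lactone requires.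

Step 8
Reactants: 12 2-(furan-3-yl)ethan-1-ol
Product: 13 3-(2-iodoethyl)furan
Conditions: I2, PPh3, imidazole, CH2Cl2, 0 °C to rt
Reagents that add atoms: iodine, II
Why: Appel-type iodination of a primary alcohol under neutral conditions that the furan tolerates.

Step 9
Reactants: 11 tert-butyl (1S,2R,3S)-2-(dimethoxymethyl)-1,3-dimethyl-3-(morpholine-4-carbonyl)cyclohexane-1-carboxylate; 13 3-(2-iodoethyl)furan
Product: 16 tert-butyl (1S,2R,3S)-2-formyl-3-[3-(furan-3-yl)propanoyl]-1,3-dimethylcyclohexane-1-carboxylate, via organolithium 14 (not isolated), via ketone acetal 15 (not isolated)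
Conditions: 13, t-BuLi (2 equiv per 13), Et2O, −78 °C; then 11, THF, −78 to 0 °C; then 1 M HCl, THF, rt
Reagents that add atoms: water, O
Why: Iodine–lithium exchange gives the primary organolithium, which adds once to the morpholine amide (stable tetrahedral intermediate, ketone released on work-up) while the hindered tert-butyl ester is inert, and the same dilute acid hydrolyses the dimethyl acetal.

Step 10
Reactants: 16 tert-butyl (1S,2R,3S)-2-formyl-3-[3-(furan-3-yl)propanoyl]-1,3-dimethylcyclohexane-1-carboxylate; 17 1-(triphenyl-λ5-phosphanylidene)propan-2-one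
Product: 18 tert-butyl (1S,2R,3S)-3-[3-(furan-3-yl)propanoyl]-1,3-dimethyl-2-[(1E)-3-oxobut-1-en-1-yl]cyclohexane-1-carboxylate
Conditions: toluene, 90 °C
Reagents that add atoms: none
Why: Wittig olefination with a stabilised ylide gives the (E)-enone under neutral conditions that neither epimerise C3a nor trigger aldol closure of the 1,4-keto aldehyde.

Step 11
Reactants: 18 tert-butyl (1S,2R,3S)-3-[3-(furan-3-yl)propanoyl]-1,3-dimethyl-2-[(1E)-3-oxobut-1-en-1-yl]cyclohexane-1-carboxylate
Product: 19 tert-butyl (1S,2R,3S)-2-[(2R,3S)-3-acetyloxiran-2-yl]-3-[3-(furan-3-yl)propanoyl]-1,3-dimethylcyclohexane-1-carboxylate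
Conditions: La(O-i-Pr)3 (10 mol%), (R)-BINOL (10 mol%), Ph3As=O (10 mol%), t-BuOOH, 4 Å molecular sieves, THF, rt
Reagents that add atoms: tert-butyl hydroperoxide, CC(C)(C)OO
Why: Catalytic asymmetric nucleophilic epoxidation of the (E)-enone leaves the furan and the isolated ketone untouched, gives the trans epoxide from the alkene geometry, and its face (αS,βR by analogy with simple enones) is chosen by the BINOL ligand.

Step 12
Reactants: 19 tert-butyl (1S,2R,3S)-2-[(2R,3S)-3-acetyloxiran-2-yl]-3-[3-(furan-3-yl)propanoyl]-1,3-dimethylcyclohexane-1-carboxylate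
Product: 20 (3S,3aR,4S,7aS)-4-[3-(furan-3-yl)propanoyl]-3-[(1S)-1-hydroxy-2-oxopropyl]-4,7a-dimethylhexahydro-2-benzofuran-1(3H)-one
Conditions: TFA, CH2Cl2, 0 °C; aq. NaHCO3 work-up
Reagents that add atoms: none
Why: Acid-promoted 5-exo opening of the epoxide by the cis-disposed tert-butyl ester carbonyl (loss of isobutene) occurs with inversion at the carbon remote from the ketone, giving the cis-fused γ-lactone with (3S) and the free (1S) α-hydroxyl.

Step 13
Reactants: 20 (3S,3aR,4S,7aS)-4-[3-(furan-3-yl)propanoyl]-3-[(1S)-1-hydroxy-2-oxopropyl]-4,7a-dimethylhexahydro-2-benzofuran-1(3H)-one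
Product: 21 (1S)-1-[(1S,3aS,7S,7aR)-7-[3-(furan-3-yl)propanoyl]-3a,7-dimethyl-3-oxooctahydro-2-benzofuran-1-yl]-2-oxopropyl acetate (CNP0170401.2)
Conditions: Ac2O, pyridine, DMAP (cat.), CH2Cl2, 0 °C
Reagents that add atoms: acetic anhydride, CC(=O)OC(C)=O
Why: Acetylation of the only free hydroxyl under mild base that should not epimerise the α-acyloxy ketone centre.

Compound list
1 | tert-butyl acrylate | C=CC(=O)OC(C)(C)C | starting material
2 | 2,2-dimethoxyacetaldehyde | COC(OC)C=O | starting material
3 | tert-butyl 3-hydroxy-4,4-dimethoxy-2-methylidenebutanoate (racemic) | C=C(C(O)C(OC)OC)C(=O)OC(C)(C)C | intermediate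
4 | tert-butyl 3-[(tert-butoxycarbonyl)oxy]-4,4-dimethoxy-2-methylidenebutanoate (racemic) | C=C(C(OC(=O)OC(C)(C)C)C(OC)OC)C(=O)OC(C)(C)C | intermediate
5 | 1-(morpholin-4-yl)butane-1,3-dione | CC(=O)CC(=O)N1CCOCC1 | starting material
6 | 2-methyl-1-(morpholin-4-yl)butane-1,3-dione (racemic) | CC(=O)C(C)C(=O)N1CCOCC1 | intermediate
7 | tert-butyl (3R,4R)-4-acetyl-3-(dimethoxymethyl)-4-methyl-2-methylidene-5-(morpholin-4-yl)-5-oxopentanoate | C=C(C(=O)OC(C)(C)C)[C@H](C(OC)OC)[C@](C)(C(C)=O)C(=O)N1CCOCC1 | intermediate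
8 | tert-butyl (1R,2S,3R)-2-(dimethoxymethyl)-3-methyl-3-(morpholine-4-carbonyl)-4-oxocyclohexane-1-carboxylate | CC(C)(C)OC(=O)[C@@H]1CCC(=O)[C@](C)(C(=O)N2CCOCC2)[C@H]1C(OC)OC | intermediate
9 | tert-butyl (1R,5R,6S)-6-(dimethoxymethyl)-5-methyl-5-(morpholine-4-carbonyl)-4-[(trifluoromethanesulfonyl)oxy]cyclohex-3-ene-1-carboxylate | CC(C)(C)OC(=O)[C@@H]1CC=C(OS(=O)(=O)C(F)(F)F)[C@](C)(C(=O)N2CCOCC2)[C@H]1C(OC)OC | intermediate
10 | tert-butyl (1R,2S,3S)-2-(dimethoxymethyl)-3-methyl-3-(morpholine-4-carbonyl)cyclohexane-1-carboxylate | CC(C)(C)OC(=O)[C@@H]1CCC[C@](C)(C(=O)N2CCOCC2)[C@H]1C(OC)OC | intermediate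
11 | tert-butyl (1S,2R,3S)-2-(dimethoxymethyl)-1,3-dimethyl-3-(morpholine-4-carbonyl)cyclohexane-1-carboxylate | CC(C)(C)OC(=O)[C@@]1(C)CCC[C@](C)(C(=O)N2CCOCC2)[C@H]1C(OC)OC | intermediate
12 | 2-(furan-3-yl)ethan-1-ol | OCCc1ccoc1 | starting material
13 | 3-(2-iodoethyl)furan | ICCc1ccoc1 | intermediate
14 | [2-(furan-3-yl)ethyl]lithium | [Li]CCc1ccoc1 | intermediate
15 | tert-butyl (1S,2R,3S)-2-(dimethoxymethyl)-3-[3-(furan-3-yl)propanoyl]-1,3-dimethylcyclohexane-1-carboxylate | CC(C)(C)OC(=O)[C@@]1(C)CCC[C@](C)(C(=O)CCc2ccoc2)[C@H]1C(OC)OC | intermediate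
16 | tert-butyl (1S,2R,3S)-2-formyl-3-[3-(furan-3-yl)propanoyl]-1,3-dimethylcyclohexane-1-carboxylate | CC(C)(C)OC(=O)[C@@]1(C)CCC[C@](C)(C(=O)CCc2ccoc2)[C@H]1C=O | intermediate
17 | 1-(triphenyl-λ5-phosphanylidene)propan-2-one | CC(=O)C=P(c1ccccc1)(c1ccccc1)c1ccccc1 | starting material
18 | tert-butyl (1S,2R,3S)-3-[3-(furan-3-yl)propanoyl]-1,3-dimethyl-2-[(1E)-3-oxobut-1-en-1-yl]cyclohexane-1-carboxylate | CC(C)(C)OC(=O)[C@@]1(C)CCC[C@](C)(C(=O)CCc2ccoc2)[C@H]1/C=C/C(C)=O | intermediate
19 | tert-butyl (1S,2R,3S)-2-[(2R,3S)-3-acetyloxiran-2-yl]-3-[3-(furan-3-yl)propanoyl]-1,3-dimethylcyclohexane-1-carboxylate | CC(C)(C)OC(=O)[C@@]1(C)CCC[C@](C)(C(=O)CCc2ccoc2)[C@H]1[C@H]3O[C@@H]3C(C)=O | intermediate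
20 | (3S,3aR,4S,7aS)-4-[3-(furan-3-yl)propanoyl]-3-[(1S)-1-hydroxy-2-oxopropyl]-4,7a-dimethylhexahydro-2-benzofuran-1(3H)-one | O[C@H](C(C)=O)[C@H]1OC(=O)[C@@]2(C)CCC[C@](C)(C(=O)CCc3ccoc3)[C@@H]12 | intermediate
21 | (1S)-1-[(1S,3aS,7S,7aR)-7-[3-(furan-3-yl)propanoyl]-3a,7-dimethyl-3-oxooctahydro-2-benzofuran-1-yl]-2-oxopropyl acetate | CC(=O)O[C@H](C(C)=O)[C@H]1OC(=O)[C@@]2(C)CCC[C@](C)(C(=O)CCc3ccoc3)[C@@H]12 | target

Total step count: 13. Longest linear sequence: 11 steps (steps 1, 2, 4, 5, 6, 7, 9, 10, 11, 12, 13); steps 3 and 8 are one-step side branches.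

Steps most likely to fail

Step 4 (key step). What may go wrong: poor discrimination between the two faces of the enolate of 6 in the allylation (epimers at C4), or migration of the exocyclic double bond into conjugation before the Michael closure. Fallback, with the order of bond formation reversed (C6–C7 first): setting out from 3, bromination with allylic transposition (NBS, Me2S, CH2Cl2) gives tert-butyl (2Z)-2-(bromomethyl)-4,4-dimethoxybut-2-enoate F1. The dianion of 6 (NaH, then n-BuLi, THF, −20 °C) is alkylated at its terminal methyl carbon by F1 to give tert-butyl (2E)-2-(2,2-dimethoxyethylidene)-6-methyl-7-(morpholin-4-yl)-5,7-dioxoheptanoate F2. An intramolecular Michael addition of the 2-methyl-1,3-dicarbonyl unit onto the enoate under chiral phase-transfer catalysis (N-(9-anthracenylmethyl)cinchonidinium or -cinchoninium bromide, whichever pseudo-enantiomer gives (1R,2S,3R)-8; Cs2CO3, toluene) then closes C3a–C4 through a ring-constrained transition state and comes back to 8.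

Step 9. What may go wrong: no addition of the organolithium to the very hindered amide carbonyl, or aldol closure between the new ketone and the aldehyde during the acidic hydrolysis. Fallback, changing the oxidation level at the amide carbon stepwise: setting out from 11, Cp2Zr(H)Cl (THF, rt) reduces the tertiary amide to the far more electrophilic aldehyde tert-butyl (1S,2R,3S)-2-(dimethoxymethyl)-3-formyl-1,3-dimethylcyclohexane-1-carboxylate F3. Addition of 14 (Et2O, −78 °C) gives tert-butyl (1S,2R,3S)-2-(dimethoxymethyl)-3-[3-(furan-3-yl)-1-hydroxypropyl]-1,3-dimethylcyclohexane-1-carboxylate F4 as a mixture of carbinol epimers, and Dess–Martin periodinane (CH2Cl2, NaHCO3) oxidises it to 15. Here 15 is isolated and hydrolysed to 16 with pyridinium p-toluenesulfonate in wet acetone immediately before step 10.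

Step 11. What may go wrong: mismatched facial selectivity of the catalyst on the crowded enone, or conjugate closure of the side-chain ketone enolate onto the enone under the basic peroxide conditions. Fallback, an aldol construction in place of olefination and epoxidation: setting out from 16, the L-proline-catalysed anti-selective aldol reaction with hydroxyacetone (DMSO, rt) gives tert-butyl (1S,2R,3S)-2-[(1S,2S)-1,2-dihydroxy-3-oxobutyl]-3-[3-(furan-3-yl)propanoyl]-1,3-dimethylcyclohexane-1-carboxylate F5, with both carbinol centres set by the catalyst. TFA in CH2Cl2 then lactonises the ring-adjacent hydroxyl onto the tert-butyl ester with retention and comes back to 20.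

Further compounds
F1 | step 4 | tert-butyl (2Z)-2-(bromomethyl)-4,4-dimethoxybut-2-enoate | BrC/C(C(=O)OC(C)(C)C)=C\C(OC)OC
F2 | step 4 | tert-butyl (2E)-2-(2,2-dimethoxyethylidene)-6-methyl-7-(morpholin-4-yl)-5,7-dioxoheptanoate | CC(C)(C)OC(=O)/C(CCC(=O)C(C)C(=O)N1CCOCC1)=C/C(OC)OC
F3 | step 9 | tert-butyl (1S,2R,3S)-2-(dimethoxymethyl)-3-formyl-1,3-dimethylcyclohexane-1-carboxylate | CC(C)(C)OC(=O)[C@@]1(C)CCC[C@](C)(C=O)[C@H]1C(OC)OC
F4 | step 9 | tert-butyl (1S,2R,3S)-2-(dimethoxymethyl)-3-[3-(furan-3-yl)-1-hydroxypropyl]-1,3-dimethylcyclohexane-1-carboxylate (carbinol epimers) | CC(C)(C)OC(=O)[C@@]1(C)CCC[C@](C)(C(O)CCc2ccoc2)[C@H]1C(OC)OC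
F5 | step 11 | tert-butyl (1S,2R,3S)-2-[(1S,2S)-1,2-dihydroxy-3-oxobutyl]-3-[3-(furan-3-yl)propanoyl]-1,3-dimethylcyclohexane-1-carboxylate | CC(C)(C)OC(=O)[C@@]1(C)CCC[C@](C)(C(=O)CCc2ccoc2)[C@H]1[C@H](O)[C@H](O)C(C)=O
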